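The south-east, east and west runs had the same charges of electrophile and nucleophile and differed in free base, and at 50 min they read 68.0%, 66.8% and 68.3% of electrophile at 30 mM, 56 mM and 68 mM of base. That spread of 1.5 percentage points is less than the 5 points that counts as a change.

| flask | electrophile | nucleophile | free base | remark | time |
|---|---|---|---|---|---|
| south-east | 33 mM | 66 mM | 30 mM | run made earlier |  |
| east | 33 mM | 66 mM | 56 mM | run made earlier |  |
| west | 33 mM | 66 mM | 68 mM | run made earlier |  |
| delta | 33 mM | 66.0 mM | 79.0 mM |  | 50 min |
| epsilon | 33 mM | 66.0 mM | 40.0 mM |  | 50 min |

| run | time / min | electrophile / % | target / % |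
|---|---|---|---|
| south-east | 6.00 | 95.3 | 5.8 |
| south-east | 20.0 | 84.1 | 15.5 |
| south-east | 30.0 | 76.2 | 22.2 |
| south-east | 50.0 | 68.0 | 31.7 |
| east | 4.00 | 97.8 | 2.9 |
| east | 10.0 | 91.9 | 8.9 |
| east | 20.0 | 81.8 | 16.3 |
| east | 50.0 | 66.8 | 32.3 |
| west | 6.00 | 94.0 | 4.8 |
| west | 20.0 | 84.4 | 17.0 |
| west | 30.0 | 77.2 | 22.8 |
| west | 50.0 | 68.3 | 31.2 |

(each reading ± 1 percentage point)

- part of the electrophile that has reacted at the end, delta
- part of the electrophile that has reacted at the end, epsilon
- what raising the concentration of free base from its lowest to its highest value here does to the part of the electrophile that has reacted (changes below 5 percentage points count as none) (it falls / no change / it rises)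

- amounts and yields of target count crystals too
- given per volume of solution although it is solid: crystals
- the numbers in the tables scatter with a standard deviation of 1 percentage point
- on the list of suspects stand: acid set free + free base <-> salt of the base; nucleophile + acid set free <-> protonated nucleophile; nucleophile + target -> over-reaction product; crystals <-> target; electrophile + nucleophile <-> acid set free + target

I carried one number from the readings at 20.0 min, whose mean left 83.4% of the electrophile: the pace, which is the reciprocal of the fraction left, less one, divided by the time, 0.00993 /min (an apparent second-order rate constant times the charge of nucleophile). It supposes that each electrophile costs two nucleophile, one to react and one to take up the acid set free, so that the nucleophile, charged at twice the electrophile, falls in step with it.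

The curve then starts with a slope equal to the pace and bends smoothly, with no knee. I expected the slope at 50 min to be 44.7% of the starting one, and the electrophile to cross half at 101 min, and the reckoned curve showed no level short of zero. At 50 min this left 66.8%, which was 0.87 points from the mean reading of 67.7%, so I reckoned 33.2% reacted in delta and in epsilon, with delta's base a little beyond the tested range.

The forecast gave 32.3% for delta (29.5% to 35.5%), 32.3% for epsilon (30% to 35%) and no change, reasoning that the “base therefore captures the acid”; my figure stood 0.90 points above it.

    acid set free + free base ⇌ salt of the base (K = 84000 /M, k = 3.70 /M/min)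
    nucleophile + acid set free ⇌ protonated nucleophile, settled at all times (K = 20000 /M)
    nucleophile + target → over-reaction product (k = 0.0190 /M/min)
    crystals ⇌ target, rate k4*(cs4 - [target]) while solid is left; crystals form when [target] > cs4 (solubility = 14.0 mM, k = 0.390 /min)
    electrophile + nucleophile ⇌ acid set free + target (K = 21.0, k = 0.150 /M/min)

Delta and epsilon both gave 33.1%, with no change. In epsilon at 50.0 min, protonated nucleophile stood at 10.9 mM against 0.0456 mM of salt of the base. Epsilon had not come to rest: at 180 min the pace gives 35.9% of electrophile, and that flask held 36.3%. At 500 min the pace gives 16.8%, and epsilon held 16.8%, with 83.2% reacted, 32.5% as crystals and 8.24% as over-reaction product.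

All runs were computed from invented constants.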